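The route rests on one cut: the σ-bond between alkene carbon C4′ and acetoxy carbon C5′ of the side chain (C1′ on ring C6). Step 10 unites, in one operation, an (E)-alkenyl iodide that already carries the dihydropyranone ring, the silylated C1′ carbinol and the C2′ methoxy group with the α-oxy radical released by photoredox decarboxylation of an L-threonine-derived dioxolane carboxylate under nickel catalysis. The step exploits the threo C5′/C6′ diol and its C7′ methyl: held in a trans-2,2,5-trimethyl-1,3-dioxolane ring, the C6′ methyl directs the new bond at C5′ to the opposite face, while the threonine carboxyl carbon leaves as CO2.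

Key step: step 10

Remark: C2–C6 denote the pyranone ring atoms and C1′–C7′ the side chain counted from the ring; 1 and 12 (the acetonide methyl ester made from L-threonine) are taken as catalogue compounds.

Step 1
Reactants: 1 (E)-pent-2-en-4-yn-1-ol
Product: 3 (2E,4E)-5-iodopenta-2,4-dien-1-ol, via dienylzirconocene chloride 2 (not isolated)
Conditions: Cp2Zr(H)Cl (2.2 equiv), THF, 0 °C to rt; then I2, 0 °C
Reagents that add atoms: iodine, II
Why: Hydrozirconation–iodination: after the first equivalent of Schwartz reagent is consumed by the hydroxyl, the second adds syn to the terminal alkyne with zirconium at the terminal carbon, and iodinolysis with retention should give only the (E)-iodide.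

Step 2
Reactants: 3 (2E,4E)-5-iodopenta-2,4-dien-1-ol
Product: 4 (2E,4E)-5-iodopenta-2,4-dienal
Conditions: MnO2 (excess), CH2Cl2, rt
Reagents that add atoms: none
Why: MnO2 oxidation is selective for the activated dienylic alcohol and should leave the geometry of the iodo-diene untouched.

Step 3
Reactants: 4 (2E,4E)-5-iodopenta-2,4-dienal
Product: 6 (4S,5E,7E)-8-iodoocta-1,5,7-trien-4-ol, via diisopinocampheylborinate ester 5 (not isolated)
Conditions: (−)-Ipc2B(allyl) (1 M in pentane), Et2O, −78 °C; then NaOH, H2O2, 0 °C to rt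
Reagents that add atoms: (−)-B-allyldiisopinocampheylborane, C=CCB([C@@H]1C[C@@H]2C[C@H]([C@H]1C)C2(C)C)[C@@H]1C[C@@H]2C[C@H]([C@H]1C)C2(C)C
Why: Brown allylboration through a chair Zimmerman–Traxler transition state, in which the isopinocampheyl groups derived from (+)-α-pinene deliver allyl to the Si face of the enal and set the carbinol (future C6) as S.

Step 4
Reactants: 6 (4S,5E,7E)-8-iodoocta-1,5,7-trien-4-ol
Product: 7 (1S)-1-[(2S,3S)-3-[(E)-2-iodoethenyl]oxiran-2-yl]but-3-en-1-ol
Conditions: Ti(OiPr)4 (0.2 equiv), L-(+)-DIPT (0.25 equiv), TBHP (decane), 4 Å MS, CH2Cl2, −20 °C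
Reagents that add atoms: tert-butyl hydroperoxide, CC(C)(C)OO
Why: Sharpless asymmetric epoxidation in its matched mode: the titanium tartrate bound to the (S)-carbinol epoxidises only the adjacent alkene and should give the erythro (2S,3S)-epoxide (future C1′, C2′), while any minor (R)-alcohol is the slow-reacting enantiomer and is left behind.

Step 5
Reactants: 7 (1S)-1-[(2S,3S)-3-[(E)-2-iodoethenyl]oxiran-2-yl]but-3-en-1-ol
Product: 8 (1S)-1-[(2S,3S)-3-[(E)-2-iodoethenyl]oxiran-2-yl]but-3-en-1-yl prop-2-enoate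
Conditions: acryloyl chloride, iPr2NEt, CH2Cl2, −78 to 0 °C
Reagents that add atoms: acryloyl chloride, C=CC(=O)Cl
Why: O-acylation of the secondary alcohol under basic conditions that should leave the acid-sensitive vinyl epoxide intact.

Step 6
Reactants: 8 (1S)-1-[(2S,3S)-3-[(E)-2-iodoethenyl]oxiran-2-yl]but-3-en-1-yl prop-2-enoate
Product: 9 (6S)-6-[(2S,3S)-3-[(E)-2-iodoethenyl]oxiran-2-yl]-5,6-dihydro-2H-pyran-2-one
Conditions: second-generation Grubbs catalyst (5 mol%), CH2Cl2 (5 mM), 40 °C
Reagents that add atoms: none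
Why: Ring-closing metathesis between the terminal allyl alkene and the acrylate closes the six-membered unsaturated lactone with loss of ethylene, and the 1,2-disubstituted iodoalkene should not engage the ruthenium carbene.

Step 7
Reactants: 9 (6S)-6-[(2S,3S)-3-[(E)-2-iodoethenyl]oxiran-2-yl]-5,6-dihydro-2H-pyran-2-one
Product: 10 (6S)-6-[(1S,2R,3E)-1-hydroxy-4-iodo-2-methoxybut-3-en-1-yl]-5,6-dihydro-2H-pyran-2-one
Conditions: MeOH (10 equiv), BF3·OEt2 (0.2 equiv), CH2Cl2, −40 to −20 °C
Reagents that add atoms: methanol, CO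
Why: Lewis acid-catalysed alcoholysis of a vinyl epoxide: methanol attacks the allylic carbon C2′ in SN2 fashion with inversion (C1′ is deactivated by the neighbouring lactone oxygen), which should give the anti pattern with C2′ R and C1′ S.

Step 8
Reactants: 10 (6S)-6-[(1S,2R,3E)-1-hydroxy-4-iodo-2-methoxybut-3-en-1-yl]-5,6-dihydro-2H-pyran-2-one
Product: 11 (6S)-6-[(1S,2R,3E)-1-(tert-butyldimethylsilyloxy)-4-iodo-2-methoxybut-3-en-1-yl]-5,6-dihydro-2H-pyran-2-one
Conditions: TBSOTf, 2,6-lutidine, CH2Cl2, −78 to 0 °C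
Reagents that add atoms: tert-butyldimethylsilyl triflate, CC(C)(C)[Si](C)(C)OS(=O)(=O)C(F)(F)F
Why: Silylation of the hindered secondary alcohol with the silyl triflate, which keeps C1′–OH out of the later acetylation and out of oxa-Michael addition to the enoate.

Step 9
Reactants: 12 methyl (4S,5R)-2,2,5-trimethyl-1,3-dioxolane-4-carboxylate
Product: 13 cesium (4S,5R)-2,2,5-trimethyl-1,3-dioxolane-4-carboxylate
Conditions: CsOH·H2O (1.0 equiv), MeOH/H2O, 0 °C to rt; evaporate to dryness
Reagents that add atoms: cesium hydroxide, [Cs+].[OH-]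
Why: Ester saponification gives the carboxylate salt directly, so the acid-labile acetonide never meets free acid, and the α-centre need not be preserved because it becomes a radical.

Step 10
Reactants: 11 (6S)-6-[(1S,2R,3E)-1-(tert-butyldimethylsilyloxy)-4-iodo-2-methoxybut-3-en-1-yl]-5,6-dihydro-2H-pyran-2-one; 13 cesium (4S,5R)-2,2,5-trimethyl-1,3-dioxolane-4-carboxylate (1.5 equiv)
Product: 15 (6S)-6-[(1S,2R,3E)-1-(tert-butyldimethylsilyloxy)-2-methoxy-4-[(4R,5R)-2,2,5-trimethyl-1,3-dioxolan-4-yl]but-3-en-1-yl]-5,6-dihydro-2H-pyran-2-one, via dioxolan-4-yl radical 14 (not isolated)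
Conditions: Ir[dF(CF3)ppy]2(dtbbpy)PF6 (1 mol%), NiCl2·glyme (5 mol%), dtbbpy (5 mol%), degassed DMSO, blue LEDs (450 nm), 25 °C
Reagents that add atoms: none
Why: This is the known decarboxylative vinylation of α-oxy carboxylic acids by dual photoredox/nickel catalysis: the excited iridium complex oxidises carboxylate 13, loss of CO2 gives the nucleophilic α-oxy radical 14, zerovalent nickel inserts into the C–I bond of 11, the divalent alkenylnickel iodide captures 14, and reductive elimination from trivalent nickel forms the C4′–C5′ bond before the reduced photocatalyst returns nickel to the zerovalent state. No ring is closed. The one new stereocentre, C5′, is controlled by the dioxolane ring: the planar radical carbon bonds on the face opposite the C6′ methyl, which should give the trans-4,5-disubstituted dioxolane (C5′ R) from either C4 epimer of 13. Insertion and reductive elimination keep the E geometry of C3′=C4′. The step needs chemoselectivity for capture of 14 by nickel over conjugate addition to the lactone; the enoate is endocyclic and β-substituted, hence a slow radical acceptor, 13 is used in excess, and the C1′ silyl ether leaves no free hydroxyl.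

Step 11
Reactants: 15 (6S)-6-[(1S,2R,3E)-1-(tert-butyldimethylsilyloxy)-2-methoxy-4-[(4R,5R)-2,2,5-trimethyl-1,3-dioxolan-4-yl]but-3-en-1-yl]-5,6-dihydro-2H-pyran-2-one
Product: 16 (6S)-6-[(1S,2R,3E,5R,6R)-1-(tert-butyldimethylsilyloxy)-5,6-dihydroxy-2-methoxyhept-3-en-1-yl]-5,6-dihydro-2H-pyran-2-one
Conditions: AcOH/H2O (4:1), 45 °C
Reagents that add atoms: none
Why: Acid hydrolysis of the isopropylidene acetal, which the hindered secondary silyl ether, the allylic methyl ether and the lactone should tolerate.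

Step 12
Reactants: 16 (6S)-6-[(1S,2R,3E,5R,6R)-1-(tert-butyldimethylsilyloxy)-5,6-dihydroxy-2-methoxyhept-3-en-1-yl]-5,6-dihydro-2H-pyran-2-one
Product: 17 (6S)-6-[(1S,2R,3E,5R,6R)-5,6-diacetoxy-1-(tert-butyldimethylsilyloxy)-2-methoxyhept-3-en-1-yl]-5,6-dihydro-2H-pyran-2-one
Conditions: Ac2O, pyridine, DMAP (cat.), CH2Cl2, 0 °C to rt
Reagents that add atoms: acetic anhydride, CC(=O)OC(C)=O
Why: DMAP-catalysed acetylation of the two free secondary hydroxyls at C5′ and C6′ while C1′ is still silylated.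

Step 13
Reactants: 17 (6S)-6-[(1S,2R,3E,5R,6R)-5,6-diacetoxy-1-(tert-butyldimethylsilyloxy)-2-methoxyhept-3-en-1-yl]-5,6-dihydro-2H-pyran-2-one
Product: 18 (6S)-6-[(1S,2R,3E,5R,6R)-5,6-diacetoxy-1-hydroxy-2-methoxyhept-3-en-1-yl]-5,6-dihydro-2H-pyran-2-one
Conditions: HF·pyridine, pyridine, THF, 0 °C to rt
Reagents that add atoms: none
Why: Fluoride-mediated desilylation under buffered, weakly acidic conditions, which should avoid acetyl migration, lactone opening and oxa-Michael closure of the freed C1′ alcohol.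

Compound list
1 | (E)-pent-2-en-4-yn-1-ol | OC/C=C/C#C | starting material
2 | O-zirconated (1E,3E)-dienylzirconocene chloride, Cp2Zr(Cl)–O–CH2–CH=CH–CH=CH–Zr(Cl)Cp2 | Cl[Zr](C1C=CC=C1)(C1C=CC=C1)OC/C=C/C=C/[Zr](Cl)(C1C=CC=C1)C1C=CC=C1 | intermediate
3 | (2E,4E)-5-iodopenta-2,4-dien-1-ol | OC/C=C/C=C/I | intermediate
4 | (2E,4E)-5-iodopenta-2,4-dienal | O=C/C=C/C=C/I | intermediate
5 | (4S,5E,7E)-8-iodoocta-1,5,7-trien-4-yl diisopinocampheylborinate | I/C=C/C=C/[C@@H](OB([C@@H]1C[C@@H]2C[C@H]([C@H]1C)C2(C)C)[C@@H]1C[C@@H]2C[C@H]([C@H]1C)C2(C)C)CC=C | intermediate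
6 | (4S,5E,7E)-8-iodoocta-1,5,7-trien-4-ol | I/C=C/C=C/[C@@H](O)CC=C | intermediate
7 | (1S)-1-[(2S,3S)-3-[(E)-2-iodoethenyl]oxiran-2-yl]but-3-en-1-ol | I/C=C/[C@@H]1O[C@H]1[C@@H](O)CC=C | intermediate
8 | (1S)-1-[(2S,3S)-3-[(E)-2-iodoethenyl]oxiran-2-yl]but-3-en-1-yl prop-2-enoate | I/C=C/[C@@H]1O[C@H]1[C@@H](OC(=O)C=C)CC=C | intermediate
9 | (6S)-6-[(2S,3S)-3-[(E)-2-iodoethenyl]oxiran-2-yl]-5,6-dihydro-2H-pyran-2-one | I/C=C/[C@@H]1O[C@H]1[C@@H]2CC=CC(=O)O2 | intermediate
10 | (6S)-6-[(1S,2R,3E)-1-hydroxy-4-iodo-2-methoxybut-3-en-1-yl]-5,6-dihydro-2H-pyran-2-one | CO[C@H](/C=C/I)[C@@H](O)[C@@H]1CC=CC(=O)O1 | intermediate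
11 | (6S)-6-[(1S,2R,3E)-1-(tert-butyldimethylsilyloxy)-4-iodo-2-methoxybut-3-en-1-yl]-5,6-dihydro-2H-pyran-2-one | CO[C@H](/C=C/I)[C@@H](O[Si](C)(C)C(C)(C)C)[C@@H]1CC=CC(=O)O1 | intermediate
12 | methyl (4S,5R)-2,2,5-trimethyl-1,3-dioxolane-4-carboxylate | COC(=O)[C@H]1OC(C)(C)O[C@@H]1C | starting material
13 | cesium (4S,5R)-2,2,5-trimethyl-1,3-dioxolane-4-carboxylate | [Cs+].[O-]C(=O)[C@H]1OC(C)(C)O[C@@H]1C | intermediate
14 | (5R)-2,2,5-trimethyl-1,3-dioxolan-4-yl radical | [CH]1OC(C)(C)O[C@@H]1C | intermediate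
15 | (6S)-6-[(1S,2R,3E)-1-(tert-butyldimethylsilyloxy)-2-methoxy-4-[(4R,5R)-2,2,5-trimethyl-1,3-dioxolan-4-yl]but-3-en-1-yl]-5,6-dihydro-2H-pyran-2-one | CO[C@H](/C=C/[C@H]1OC(C)(C)O[C@@H]1C)[C@@H](O[Si](C)(C)C(C)(C)C)[C@@H]2CC=CC(=O)O2 | intermediate
16 | (6S)-6-[(1S,2R,3E,5R,6R)-1-(tert-butyldimethylsilyloxy)-5,6-dihydroxy-2-methoxyhept-3-en-1-yl]-5,6-dihydro-2H-pyran-2-one | CO[C@H](/C=C/[C@@H](O)[C@@H](C)O)[C@@H](O[Si](C)(C)C(C)(C)C)[C@@H]1CC=CC(=O)O1 | intermediate
17 | (6S)-6-[(1S,2R,3E,5R,6R)-5,6-diacetoxy-1-(tert-butyldimethylsilyloxy)-2-methoxyhept-3-en-1-yl]-5,6-dihydro-2H-pyran-2-one | CO[C@H](/C=C/[C@@H](OC(C)=O)[C@@H](C)OC(C)=O)[C@@H](O[Si](C)(C)C(C)(C)C)[C@@H]1CC=CC(=O)O1 | intermediate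
18 | (6S)-6-[(1S,2R,3E,5R,6R)-5,6-diacetoxy-1-hydroxy-2-methoxyhept-3-en-1-yl]-5,6-dihydro-2H-pyran-2-one | CO[C@H](/C=C/[C@@H](OC(C)=O)[C@@H](C)OC(C)=O)[C@@H](O)[C@@H]1CC=CC(=O)O1 | target

Total step count: 13. Longest linear sequence: 12 steps (steps 1–8, then 10–13); step 9 runs in parallel.

Steps most likely to fail

Step 10 (key coupling). The nucleophilic radical 14 may add to the lactone enoate instead of being captured by nickel, the trans preference at C5′ may be eroded, or the alkenyl iodide may simply be reduced. The fallback is a polar union of the same two carbons (alkenylchromium plus aldehyde) and sets out from 11. Catalogue (R)-2-acetoxypropanoyl chloride is reduced with Bu3SnH and Pd(PPh3)4 to (R)-2-acetoxypropanal F1. A Nozaki–Hiyama–Kishi reaction of 11 with F1 (CrCl2, NiCl2 cat., DMSO) should give mainly the Felkin–Anh adduct, the (5′S)-allylic alcohol F2 with the 5′,6′-anti arrangement. Mitsunobu esterification of F2 with acetic acid (PPh3, DIAD) inverts C5′ and returns to the route at 17.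

Step 7 (epoxide methanolysis). The Lewis acid-bound vinyl epoxide may ionise, with loss of clean inversion at C2′, or open in the conjugate sense, or the lactone may suffer acid-induced methanolysis. The fallback is a chelation-directed opening before the lactone exists and sets out from 7. The free C6 hydroxyl of 7 binds Eu(OTf)3 (cat., MeOH), which directs methanol to the distal, allylic epoxide carbon with inversion and should give the diol (1E,3R,4S,5S)-1-iodo-3-methoxyocta-1,7-diene-4,5-diol F3. Acryloylation at the less hindered C5 hydroxyl (acryloyl chloride, 2,4,6-collidine, −78 °C) should give the mono-acrylate F4. Ring-closing metathesis with the second-generation Grubbs catalyst returns to the route at 10.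

Step 4 (epoxidation). Turnover of the secondary dienyl carbinol may be slow, and the sensitive iodovinyl epoxy alcohol may be opened by titanium over the long reaction time. The fallback makes the epoxide first and the carbinol second, and sets out from 3. Catalytic Sharpless epoxidation of the primary dienol 3 (Ti(OiPr)4, L-(+)-DET, TBHP, −20 °C) should give [(2S,3S)-3-[(E)-2-iodoethenyl]oxiran-2-yl]methanol F5. Parikh–Doering oxidation (SO3·pyridine, DMSO, iPr2NEt) gives the epoxy aldehyde F6. Brown allylboration of F6 with (−)-Ipc2B(allyl), a reagent-controlled Si-face attack in line with the Felkin–Anh preference of the epoxy aldehyde, returns to the route at 7.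

Further compounds
F1 | step 10 | (R)-2-acetoxypropanal | C[C@@H](OC(C)=O)C=O
F2 | step 10 | (2R,3S,4E,6R,7S)-7-(tert-butyldimethylsilyloxy)-3-hydroxy-6-methoxy-7-[(2S)-6-oxo-3,6-dihydro-2H-pyran-2-yl]hept-4-en-2-yl acetate | CO[C@H](/C=C/[C@H](O)[C@@H](C)OC(C)=O)[C@@H](O[Si](C)(C)C(C)(C)C)[C@@H]1CC=CC(=O)O1
F3 | step 7 | (1E,3R,4S,5S)-1-iodo-3-methoxyocta-1,7-diene-4,5-diol | CO[C@H](/C=C/I)[C@@H](O)[C@@H](O)CC=C
F4 | step 7 | (1E,3R,4S,5S)-4-hydroxy-1-iodo-3-methoxyocta-1,7-dien-5-yl prop-2-enoate | CO[C@H](/C=C/I)[C@@H](O)[C@@H](OC(=O)C=C)CC=C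
F5 | step 4 | [(2S,3S)-3-[(E)-2-iodoethenyl]oxiran-2-yl]methanol | I/C=C/[C@@H]1O[C@H]1CO
F6 | step 4 | (2R,3S)-3-[(E)-2-iodoethenyl]oxirane-2-carbaldehyde | I/C=C/[C@@H]1O[C@H]1C=O
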